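**Retrosynthetic overview**

1. The lactone ring (O1–C2–C3–C4–C4a–C8a) is closed last: asymmetric palladium-catalysed cyclocarbonylation of a 2-(1-arylvinyl)phenol forms C3–C2 and C2–O1 and sets C4 (R); desilylation then gives the target.
2. The 1,1-diarylethylene comes from a 2,4-bis(methoxymethoxy)-6-styrylbenzophenone by Peterson methylenation and MOM cleavage.
3. The benzophenone is assembled in one flask across 3,5-bis(methoxymethoxy)benzyne: an (E)-alkenylmagnesium adds (C5–vinyl bond) and the arylmagnesium so formed is acylated by a Weinreb amide (C4a–C4 bond).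
4. Feature used: ring A is a 1,2,3,5-substituted benzene in which C5 (styryl), C4a (bearing C4) and C8a (bearing O1) are contiguous and C7 bears the second oxygen; two adjacent carbon substituents beside a ring oxygen are what nucleophile-then-electrophile addition across a 3-alkoxybenzyne delivers.
5. Ring order: the three benzene rings are bought as 5-bromoresorcinol, ferulic acid and vanillic acid (two steps each to the three components); the lactone ring is the only ring formed (step 10).

Key step: step 7

Assumption: the sense of induction of the chiral diphosphine in step 10 cannot be fixed on paper for this substrate; the antipode that gives the 4R lactone is to be chosen after a test run, both antipodes being accessible.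

**Route**

Step 1
Reactants: 1 5-bromoresorcinol (5-bromobenzene-1,3-diol)
Product: 2 1-bromo-3,5-bis(methoxymethoxy)benzene
Conditions: MOMCl (2.6 equiv), iPr2NEt, CH2Cl2, 0 °C → rt
Reagents that add atoms: chloromethyl methyl ether, COCCl
Why: O-alkylation of both phenols by the reactive α-chloro ether under amine base (MOM acetal formation) gives ethers that tolerate organomagnesium reagents and whose oxygen later directs the aryne addition.

Step 2
Reactants: 2 1-bromo-3,5-bis(methoxymethoxy)benzene
Product: 3 1-bromo-2-iodo-3,5-bis(methoxymethoxy)benzene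
Conditions: NIS (1.05 equiv), MeCN, 0 °C → rt, dark
Reagents that add atoms: N-iodosuccinimide, O=C1CCC(=O)N1I
Why: Electrophilic aromatic iodination should go to C2, which is para to one MOM ether and ortho to the other, rather than to the more crowded C4 that is only ortho-activated; neutral NIS leaves the acetals intact, and the iodine fixes the site of metalation for aryne generation.

Step 3
Reactants: 4 ferulic acid [(E)-3-(4-hydroxy-3-methoxyphenyl)prop-2-enoic acid]
Product: 6 (E)-3-[4-(tert-butyldimethylsilyloxy)-3-methoxyphenyl]prop-2-enoic acid, via bis-silyl derivative 5 (not isolated)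
Conditions: TBSCl (2.3 equiv), imidazole, DMF, rt; then AcOH/THF/H2O, rt
Reagents that add atoms: tert-butyldimethylsilyl chloride, CC(C)(C)[Si](C)(C)Cl
Why: Imidazole-mediated silylation of phenol and acid, then selective hydrolysis of the labile silyl ester under mild aqueous acid, leaves the aryl silyl ether (protection followed by partial deprotection).

Step 4
Reactants: 6 (E)-3-[4-(tert-butyldimethylsilyloxy)-3-methoxyphenyl]prop-2-enoic acid
Product: 7 tert-butyl{4-[(E)-2-bromoethenyl]-2-methoxyphenoxy}dimethylsilane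
Conditions: NBS (1.05 equiv), LiOAc (0.2 equiv), MeCN/H2O, rt
Reagents that add atoms: N-bromosuccinimide, O=C1CCC(=O)N1Br
Why: Catalytic Hunsdiecker-type bromodecarboxylation, in which bromination of the electron-rich cinnamate double bond is followed by loss of CO2, should give the (E)-β-bromostyrene and is most favourable for para-oxygenated cinnamic acids.

Step 5
Reactants: 8 vanillic acid (4-hydroxy-3-methoxybenzoic acid)
Product: 9 4-hydroxy-N,3-dimethoxy-N-methylbenzamide
Conditions: MeNHOMe·HCl, EDC·HCl, HOBt, iPr2NEt, CH2Cl2, 0 °C → rt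
Reagents that add atoms: N,O-dimethylhydroxylamine hydrochloride, CNOC.Cl
Why: Carbodiimide amide coupling through the HOBt active ester, in which the amine outcompetes the phenol as nucleophile, gives the Weinreb amide without prior protection.

Step 6
Reactants: 9 4-hydroxy-N,3-dimethoxy-N-methylbenzamide
Product: 10 4-(tert-butyldimethylsilyloxy)-N,3-dimethoxy-N-methylbenzamide
Conditions: TBSCl, imidazole, DMF, rt
Reagents that add atoms: tert-butyldimethylsilyl chloride, CC(C)(C)[Si](C)(C)Cl
Why: Standard imidazole-mediated silylation of the phenol removes the acidic proton and gives an aryl silyl ether that is stable to Grignard reagents.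

Step 7
Reactants: 7 tert-butyl{4-[(E)-2-bromoethenyl]-2-methoxyphenoxy}dimethylsilane (1.6 equiv); 3 1-bromo-2-iodo-3,5-bis(methoxymethoxy)benzene (1.0 equiv); 10 4-(tert-butyldimethylsilyloxy)-N,3-dimethoxy-N-methylbenzamide (2.5 equiv)
Product: 17 [2,4-bis(methoxymethoxy)-6-{(E)-2-[4-(tert-butyldimethylsilyloxy)-3-methoxyphenyl]ethenyl}phenyl][4-(tert-butyldimethylsilyloxy)-3-methoxyphenyl]methanone, via alkenyllithium 11 (not isolated), via alkenylmagnesium bromide 12 (not isolated), via bromoarylmagnesium chloride 13 (not isolated), via aryne 14 (not isolated), via arylmagnesium bromide 15 (not isolated), via magnesium hemiaminal 16 (not isolated)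
Conditions: 7, t-BuLi (2 equiv per 7), Et2O/THF, −78 °C, then MgBr2·OEt2, −78 → 0 °C; separately 3, iPrMgCl·LiCl (1.05 equiv), THF, −40 °C; combine, 0 → 45 °C; then 10, 0 °C → rt; aq NH4Cl
Reagents that add atoms: none
Why: Iodine–magnesium exchange at C2 of 3 gives 13, which on warming loses MgBrCl to form aryne 14; the alkenyl–magnesium bond of 12 adds across the strained triple bond (carbomagnesiation) so that the vinyl carbon binds the aryne carbon remote from the neighbouring OMOM group (future C5) and magnesium ends on the carbon next to that oxygen (future C4a), and arylmagnesium 15 is then acylated by Weinreb amide 10 through chelate 16, which releases ketone 17 only on work-up (Weinreb ketone synthesis). The closest known reaction type is the addition of Grignard reagents to arynes generated from ortho-dihaloarenes by halogen–magnesium exchange, followed by an electrophilic quench, which is established for 3-alkoxyarynes; a β-arylvinyl Grignard reagent on this aryne is an untested application of it. No ring is closed and no stereocentre is formed; the step makes the two adjacent bonds C5–vinyl and C4a–C4 (chroman-2-one numbering) and joins all three aromatic rings. The regiochemistry is needed and is secured by the alkoxy group on the carbon next to the aryne: its inductive pull distorts the triple bond so that attack occurs at the distal carbon, and the carbanion develops ortho to oxygen, where MOM chelation to magnesium also holds it. The iodine makes aryne formation regiospecific, whereas deprotonation of bromide 2 by a lithium amide is expected to occur first between the two MOM ethers, where no aryne can form; the (E)-geometry is kept because bromine–lithium exchange, transmetalation to magnesium and the addition all proceed with retention at the sp2 carbon, which direct magnesium insertion would not guarantee.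

Step 8
Reactants: 17 [2,4-bis(methoxymethoxy)-6-{(E)-2-[4-(tert-butyldimethylsilyloxy)-3-methoxyphenyl]ethenyl}phenyl][4-(tert-butyldimethylsilyloxy)-3-methoxyphenyl]methanone
Product: 19 1-[2,4-bis(methoxymethoxy)-6-{(E)-2-[4-(tert-butyldimethylsilyloxy)-3-methoxyphenyl]ethenyl}phenyl]-1-[4-(tert-butyldimethylsilyloxy)-3-methoxyphenyl]ethene, via β-hydroxysilane 18 (not isolated)
Conditions: TMSCH2Li (2.5 equiv), THF, −78 → 0 °C; then AcOH, rt
Reagents that add atoms: (trimethylsilyl)methyllithium, [Li]C[Si](C)(C)C
Why: Peterson olefination, in which the small α-silyl carbanion adds to the non-enolisable ketone and the tertiary, doubly benzylic β-hydroxysilane 18 loses trimethylsilanol under weak acid, should give the alkene without exposing the styryl-substituted system to strong acid.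

Step 9
Reactants: 19 1-[2,4-bis(methoxymethoxy)-6-{(E)-2-[4-(tert-butyldimethylsilyloxy)-3-methoxyphenyl]ethenyl}phenyl]-1-[4-(tert-butyldimethylsilyloxy)-3-methoxyphenyl]ethene
Product: 21 4-{1-[4-(tert-butyldimethylsilyloxy)-3-methoxyphenyl]ethenyl}-5-{(E)-2-[4-(tert-butyldimethylsilyloxy)-3-methoxyphenyl]ethenyl}benzene-1,3-diol, via bis(trimethylsilyl) ether 20 (not isolated)
Conditions: TMSOTf (5 equiv), 2,2'-bipyridyl (7.5 equiv), CH2Cl2, 0 °C → rt; then H2O, rt
Reagents that add atoms: none
Why: Chemoselective cleavage of aryl MOM ethers by a silyl triflate buffered with 2,2'-bipyridyl converts the acetals into aryl trimethylsilyl ethers 20 with no free Brønsted acid present, and water then hydrolyses these, so the acid-sensitive 1,1-diarylethylene and the aryl TBS ethers should survive.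

Step 10
Reactants: 21 4-{1-[4-(tert-butyldimethylsilyloxy)-3-methoxyphenyl]ethenyl}-5-{(E)-2-[4-(tert-butyldimethylsilyloxy)-3-methoxyphenyl]ethenyl}benzene-1,3-diol
Product: 22 (4R)-7-hydroxy-4-[4-(tert-butyldimethylsilyloxy)-3-methoxyphenyl]-5-{(E)-2-[4-(tert-butyldimethylsilyloxy)-3-methoxyphenyl]ethenyl}-3,4-dihydro-2H-chromen-2-one
Conditions: Pd(OAc)2 (5 mol %), WingPhos-type P-stereogenic bibenzooxaphosphole diphosphine (6 mol %, antipode giving 4R), CO (20 bar), toluene, 80 °C
Reagents that add atoms: carbon monoxide, [C-]#[O+]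
Why: Asymmetric intramolecular hydroesterification (cyclocarbonylation) of a 2-(1-arylvinyl)phenol, in which a hydride of divalent palladium adds to the 1,1-disubstituted alkene with hydrogen going to the internal carbon, CO inserts into the primary alkyl–palladium bond and the ortho-phenol captures the acyl group to close the six-membered lactone, sets C4 by ligand-controlled choice of the alkene face in the hydropalladation, while the internal stilbene bond has no phenol placed to trap an acyl group and should be left.

Step 11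
Reactants: 22 (4R)-7-hydroxy-4-[4-(tert-butyldimethylsilyloxy)-3-methoxyphenyl]-5-{(E)-2-[4-(tert-butyldimethylsilyloxy)-3-methoxyphenyl]ethenyl}-3,4-dihydro-2H-chromen-2-one
Product: 23 (4R)-7-hydroxy-4-(4-hydroxy-3-methoxyphenyl)-5-[(E)-2-(4-hydroxy-3-methoxyphenyl)ethenyl]-3,4-dihydro-2H-chromen-2-one
Conditions: TBAF (2.5 equiv), AcOH (2.5 equiv), THF, 0 °C
Reagents that add atoms: none
Why: Fluoride-induced cleavage of the two aryl silyl ethers, buffered with acetic acid so that no phenoxide or hydroxide opens the aryl ester lactone, should free the target, and C4, which is not acidic under these conditions, keeps its configuration.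

**Compound list**

1 | 5-bromoresorcinol | Oc1cc(O)cc(Br)c1 | starting material
2 | 1-bromo-3,5-bis(methoxymethoxy)benzene | COCOc1cc(Br)cc(OCOC)c1 | intermediate
3 | 1-bromo-2-iodo-3,5-bis(methoxymethoxy)benzene | COCOc1cc(Br)c(I)c(OCOC)c1 | intermediate
4 | ferulic acid | COc1cc(/C=C/C(=O)O)ccc1O | starting material
5 | tert-butyldimethylsilyl (E)-3-[4-(tert-butyldimethylsilyloxy)-3-methoxyphenyl]prop-2-enoate (bis-silyl derivative, not isolated) | COc1cc(/C=C/C(=O)O[Si](C)(C)C(C)(C)C)ccc1O[Si](C)(C)C(C)(C)C | intermediate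
6 | (E)-3-[4-(tert-butyldimethylsilyloxy)-3-methoxyphenyl]prop-2-enoic acid | COc1cc(/C=C/C(=O)O)ccc1O[Si](C)(C)C(C)(C)C | intermediate
7 | tert-butyl{4-[(E)-2-bromoethenyl]-2-methoxyphenoxy}dimethylsilane | COc1cc(/C=C/Br)ccc1O[Si](C)(C)C(C)(C)C | intermediate
8 | vanillic acid | COc1cc(C(=O)O)ccc1O | starting material
9 | 4-hydroxy-N,3-dimethoxy-N-methylbenzamide | COc1cc(C(=O)N(C)OC)ccc1O | intermediate
10 | 4-(tert-butyldimethylsilyloxy)-N,3-dimethoxy-N-methylbenzamide | COc1cc(C(=O)N(C)OC)ccc1O[Si](C)(C)C(C)(C)C | intermediate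
11 | {(E)-2-[4-(tert-butyldimethylsilyloxy)-3-methoxyphenyl]ethenyl}lithium (not isolated) | COc1cc(/C=C/[Li])ccc1O[Si](C)(C)C(C)(C)C | intermediate
12 | {(E)-2-[4-(tert-butyldimethylsilyloxy)-3-methoxyphenyl]ethenyl}magnesium bromide (not isolated) | COc1cc(/C=C/[Mg]Br)ccc1O[Si](C)(C)C(C)(C)C | intermediate
13 | [2-bromo-4,6-bis(methoxymethoxy)phenyl]magnesium chloride (not isolated) | COCOc1cc(Br)c([Mg]Cl)c(OCOC)c1 | intermediate
14 | 3,5-bis(methoxymethoxy)benzyne (not isolated) | COCOC1=CC(OCOC)=CC#C1 | intermediate
15 | [2,4-bis(methoxymethoxy)-6-{(E)-2-[4-(tert-butyldimethylsilyloxy)-3-methoxyphenyl]ethenyl}phenyl]magnesium bromide (not isolated) | COc1cc(/C=C/c2cc(OCOC)cc(OCOC)c2[Mg]Br)ccc1O[Si](C)(C)C(C)(C)C | intermediate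
16 | bromomagnesium salt of the N-methoxy-N-methyl hemiaminal of ketone 17 (racemic, not isolated) | COc1cc(/C=C/c2cc(OCOC)cc(OCOC)c2C(O[Mg]Br)(N(C)OC)c2ccc(O[Si](C)(C)C(C)(C)C)c(OC)c2)ccc1O[Si](C)(C)C(C)(C)C | intermediate
17 | [2,4-bis(methoxymethoxy)-6-{(E)-2-[4-(tert-butyldimethylsilyloxy)-3-methoxyphenyl]ethenyl}phenyl][4-(tert-butyldimethylsilyloxy)-3-methoxyphenyl]methanone | COc1cc(/C=C/c2cc(OCOC)cc(OCOC)c2C(=O)c2ccc(O[Si](C)(C)C(C)(C)C)c(OC)c2)ccc1O[Si](C)(C)C(C)(C)C | intermediate
18 | 1-[2,4-bis(methoxymethoxy)-6-{(E)-2-[4-(tert-butyldimethylsilyloxy)-3-methoxyphenyl]ethenyl}phenyl]-1-[4-(tert-butyldimethylsilyloxy)-3-methoxyphenyl]-2-(trimethylsilyl)ethanol (racemic, not isolated) | COc1cc(/C=C/c2cc(OCOC)cc(OCOC)c2C(O)(C[Si](C)(C)C)c2ccc(O[Si](C)(C)C(C)(C)C)c(OC)c2)ccc1O[Si](C)(C)C(C)(C)C | intermediate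
19 | 1-[2,4-bis(methoxymethoxy)-6-{(E)-2-[4-(tert-butyldimethylsilyloxy)-3-methoxyphenyl]ethenyl}phenyl]-1-[4-(tert-butyldimethylsilyloxy)-3-methoxyphenyl]ethene | COc1cc(/C=C/c2cc(OCOC)cc(OCOC)c2C(=C)c2ccc(O[Si](C)(C)C(C)(C)C)c(OC)c2)ccc1O[Si](C)(C)C(C)(C)C | intermediate
20 | bis(trimethylsilyl) ether of diol 21 (not isolated) | COc1cc(/C=C/c2cc(O[Si](C)(C)C)cc(O[Si](C)(C)C)c2C(=C)c2ccc(O[Si](C)(C)C(C)(C)C)c(OC)c2)ccc1O[Si](C)(C)C(C)(C)C | intermediate
21 | 4-{1-[4-(tert-butyldimethylsilyloxy)-3-methoxyphenyl]ethenyl}-5-{(E)-2-[4-(tert-butyldimethylsilyloxy)-3-methoxyphenyl]ethenyl}benzene-1,3-diol | COc1cc(/C=C/c2cc(O)cc(O)c2C(=C)c2ccc(O[Si](C)(C)C(C)(C)C)c(OC)c2)ccc1O[Si](C)(C)C(C)(C)C | intermediate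
22 | (4R)-7-hydroxy-4-[4-(tert-butyldimethylsilyloxy)-3-methoxyphenyl]-5-{(E)-2-[4-(tert-butyldimethylsilyloxy)-3-methoxyphenyl]ethenyl}-3,4-dihydro-2H-chromen-2-one | COc1cc(/C=C/c2cc(O)cc3c2[C@@H](c2ccc(O[Si](C)(C)C(C)(C)C)c(OC)c2)CC(=O)O3)ccc1O[Si](C)(C)C(C)(C)C | intermediate
23 | (4R)-7-hydroxy-4-(4-hydroxy-3-methoxyphenyl)-5-[(E)-2-(4-hydroxy-3-methoxyphenyl)ethenyl]-3,4-dihydro-2H-chromen-2-one | COc1cc(/C=C/c2cc(O)cc3c2[C@@H](c2ccc(O)c(OC)c2)CC(=O)O3)ccc1O | target

**Count and risks**

Total steps: 11. Longest linear sequence: 7 steps (steps 1, 2, 7, 8, 9, 10, 11; the ferulic and vanillic branches are equally long).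

Steps most likely to fail, riskiest first:

Step 7. The aryne may be captured by arylmagnesium 13 itself, or may react with the styrene double bonds (ene or [2+2] pathways), faster than alkenylmagnesium 12 adds. The doubly ortho-substituted arylmagnesium 15 may also be acylated too slowly and end up protonated on work-up. The fallback makes the two bonds one at a time by known reactions; it sets out from 3 and 7 and returns at 17. Arylmagnesium 13 would be generated as in step 7 but held at −40 °C, where it should not eliminate. It would be added to commercial 4-(tert-butyldimethylsilyloxy)-3-methoxybenzaldehyde to give [2-bromo-4,6-bis(methoxymethoxy)phenyl][4-(tert-butyldimethylsilyloxy)-3-methoxyphenyl]methanol F1 (racemic). Dess–Martin oxidation (NaHCO3, CH2Cl2) would give [2-bromo-4,6-bis(methoxymethoxy)phenyl][4-(tert-butyldimethylsilyloxy)-3-methoxyphenyl]methanone F2. Bromide 7 would be converted by t-BuLi and 2-isopropoxy-4,4,5,5-tetramethyl-1,3,2-dioxaborolane into tert-butyl{2-methoxy-4-[(E)-2-(4,4,5,5-tetramethyl-1,3,2-dioxaborolan-2-yl)ethenyl]phenoxy}dimethylsilane F3. Suzuki–Miyaura coupling of F2 with F3 (Pd(OAc)2, SPhos, K3PO4, toluene/H2O, 60 °C) should then give 17 with the (E)-geometry retained.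

Step 10. Hydropalladation at the alkene carbon attached to a doubly ortho-substituted ring may be slow or poorly face-selective, and palladium hydride may act on the stilbene double bond (isomerisation, or hydroesterification by a phenol of another molecule). The fallback sets out from 21 and returns at 22. Oxidative cyclocarbonylation of 21 with a catalyst of divalent palladium (Pd(OAc)2, 1,4-benzoquinone, CO 1 atm, MeCN) would give 7-hydroxy-4-[4-(tert-butyldimethylsilyloxy)-3-methoxyphenyl]-5-{(E)-2-[4-(tert-butyldimethylsilyloxy)-3-methoxyphenyl]ethenyl}-2H-chromen-2-one F4. Copper hydride catalysed asymmetric conjugate reduction of this 4-arylcoumarin (Cu(OAc)2, DTBM-SEGPHOS of the antipode giving 4R, diethoxymethylsilane in excess, t-BuOH, toluene) would set C4 by hydride delivery to one face of the C3=C4 bond. After work-up, which also cleaves the transient silyl ether on the C7 phenol, this should give 22; the unactivated stilbene bond is not a conjugate acceptor and should be left.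

Step 9. Electrophilic species in the mixture (silyl triflate-activated methoxymethyl fragments or traces of triflic acid) may attack the electron-rich 1,1-diarylethylene, leading to cationic cyclisation onto the neighbouring styryl group or to oligomerisation, and the aryl TBS ethers may be partly lost. The fallback sets out from 17 and returns at 21, so that no acetal has to be cleaved once the alkene is present. The MOM ethers would be removed at the acid-tolerant ketone stage (TMSOTf, 2,2'-bipyridyl, CH2Cl2; then H2O) to give [2,4-dihydroxy-6-{(E)-2-[4-(tert-butyldimethylsilyloxy)-3-methoxyphenyl]ethenyl}phenyl][4-(tert-butyldimethylsilyloxy)-3-methoxyphenyl]methanone F5. Mitsunobu etherification with allyl alcohol (PPh3, DIAD, THF) would give [2,4-bis(allyloxy)-6-{(E)-2-[4-(tert-butyldimethylsilyloxy)-3-methoxyphenyl]ethenyl}phenyl][4-(tert-butyldimethylsilyloxy)-3-methoxyphenyl]methanone F6. Peterson methylenation as in step 8 would give 1-[2,4-bis(allyloxy)-6-{(E)-2-[4-(tert-butyldimethylsilyloxy)-3-methoxyphenyl]ethenyl}phenyl]-1-[4-(tert-butyldimethylsilyloxy)-3-methoxyphenyl]ethene F7. Allyl transfer to morpholine catalysed by zerovalent palladium (Pd(PPh3)4, THF, rt) would then free both phenols under neutral conditions to give 21.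

**Further compounds**

F1 | step 7 | [2-bromo-4,6-bis(methoxymethoxy)phenyl][4-(tert-butyldimethylsilyloxy)-3-methoxyphenyl]methanol (racemic) | COCOc1cc(Br)c(C(O)c2ccc(O[Si](C)(C)C(C)(C)C)c(OC)c2)c(OCOC)c1
F2 | step 7 | [2-bromo-4,6-bis(methoxymethoxy)phenyl][4-(tert-butyldimethylsilyloxy)-3-methoxyphenyl]methanone | COCOc1cc(Br)c(C(=O)c2ccc(O[Si](C)(C)C(C)(C)C)c(OC)c2)c(OCOC)c1
F3 | step 7 | tert-butyl{2-methoxy-4-[(E)-2-(4,4,5,5-tetramethyl-1,3,2-dioxaborolan-2-yl)ethenyl]phenoxy}dimethylsilane | COc1cc(/C=C/B2OC(C)(C)C(C)(C)O2)ccc1O[Si](C)(C)C(C)(C)C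
F4 | step 10 | 7-hydroxy-4-[4-(tert-butyldimethylsilyloxy)-3-methoxyphenyl]-5-{(E)-2-[4-(tert-butyldimethylsilyloxy)-3-methoxyphenyl]ethenyl}-2H-chromen-2-one | COc1cc(/C=C/c2cc(O)cc3oc(=O)cc(-c4ccc(O[Si](C)(C)C(C)(C)C)c(OC)c4)c23)ccc1O[Si](C)(C)C(C)(C)C
F5 | step 9 | [2,4-dihydroxy-6-{(E)-2-[4-(tert-butyldimethylsilyloxy)-3-methoxyphenyl]ethenyl}phenyl][4-(tert-butyldimethylsilyloxy)-3-methoxyphenyl]methanone | COc1cc(/C=C/c2cc(O)cc(O)c2C(=O)c2ccc(O[Si](C)(C)C(C)(C)C)c(OC)c2)ccc1O[Si](C)(C)C(C)(C)C
F6 | step 9 | [2,4-bis(allyloxy)-6-{(E)-2-[4-(tert-butyldimethylsilyloxy)-3-methoxyphenyl]ethenyl}phenyl][4-(tert-butyldimethylsilyloxy)-3-methoxyphenyl]methanone | COc1cc(/C=C/c2cc(OCC=C)cc(OCC=C)c2C(=O)c2ccc(O[Si](C)(C)C(C)(C)C)c(OC)c2)ccc1O[Si](C)(C)C(C)(C)C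
F7 | step 9 | 1-[2,4-bis(allyloxy)-6-{(E)-2-[4-(tert-butyldimethylsilyloxy)-3-methoxyphenyl]ethenyl}phenyl]-1-[4-(tert-butyldimethylsilyloxy)-3-methoxyphenyl]ethene | COc1cc(/C=C/c2cc(OCC=C)cc(OCC=C)c2C(=C)c2ccc(O[Si](C)(C)C(C)(C)C)c(OC)c2)ccc1O[Si](C)(C)C(C)(C)C
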